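**Plan**

1. Cuts: each flavone heterocycle is opened at O1–C2. The resulting 1,3-diketone is then cut at C2–C3, first in unit 1 (the 7-methoxyflavone) and then in unit 2 (the 8''-linked apigenin). This leaves a 4-oxygenated 3-(2,4,6-trioxygenated phenyl)benzoate.
2. Enabling feature: ring B of unit 1 is a 1,3,4-trisubstituted benzene. C1' carries an acyl-level carbon (flavone C2), C3' carries the phloroglucinol ring (C8'') and C4' carries oxygen. A 2-pyranone-5-carboxylate and an aryl ynol ether place ester, aryl and oxygen in exactly these positions.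
3. Ring B is therefore cut at C2'–C3' and C4'–C5' into methyl coumalate and a (2,4,6-trimethoxyphenyl)siloxyalkyne. The C3'–C8'' biaryl bond is the aryl–alkyne bond of the dienophile.
4. Forward order: aldehyde, alkyne, siloxyalkyne; ring B by cycloaddition and CO2 loss; acetyl group on the phloroglucinol ring; methyl-to-benzyl exchange; ring C of unit 2; rings A and C of unit 1 from 2',6'-dihydroxy-4'-methoxyacetophenone; hydrogenolysis.
5. The only methyl ether of the target arrives with the last building block, after all BBr3 chemistry, so no selective demethylation is needed at the end.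
6. Stereochemistry: the target has no stereocentre, so nothing has to be set.

Key step: step 3

Assumption: the target SMILES carries no stereodescriptor, so the C3'–C8'' axis is treated as configurationally undefined and all unsymmetrical biaryl intermediates are handled as racemates or interconverting rotamers.

**Route**

Step 1
Reactants: 1 2,4,6-trimethoxybenzaldehyde
Product: 2 2-ethynyl-1,3,5-trimethoxybenzene
Conditions: dimethyl (1-diazo-2-oxopropyl)phosphonate, K2CO3, MeOH (THF co-solvent), rt
Reagents that add atoms: dimethyl (1-diazo-2-oxopropyl)phosphonate, CC(=O)C(=[N+]=[N-])P(=O)(OC)OC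
Why: The Seyferth–Gilbert homologation in its Ohira–Bestmann form turns non-enolisable aryl aldehydes into terminal alkynes in one operation, under carbonate/methanol conditions that leave the aryl methyl ethers untouched.

Step 2
Reactants: 2 2-ethynyl-1,3,5-trimethoxybenzene
Product: 5 triisopropyl{[(2,4,6-trimethoxyphenyl)ethynyl]oxy}silane, via lithium acetylide 3 (not isolated), via lithium ynolate 4 (not isolated)
Conditions: n-BuLi, THF, −78 °C; LiOOt-Bu [t-BuOOH (anhydrous, decane), LiN(SiMe3)2, THF, −78 °C], −78 → 0 °C; TIPSOTf, −78 → 0 °C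
Reagents that add atoms: tert-butyl hydroperoxide, CC(C)(C)OO; triisopropylsilyl triflate, CC(C)[Si](C(C)C)(C(C)C)OS(=O)(=O)C(F)(F)F; n-butyllithium, [Li]CCCC (lithium of 3 and 4 only)
Why: Oxygen transfer from lithium tert-butyl peroxide to a lithium acetylide is the established oxidation route to lithium ynolates, and the bulky, hard TIPSOTf should trap the ynolate at oxygen rather than carbon to give a siloxyalkyne that tolerates chromatography.

Step 3
Reactants: 5 triisopropyl{[(2,4,6-trimethoxyphenyl)ethynyl]oxy}silane; 6 methyl coumalate (methyl 2-oxo-2H-pyran-5-carboxylate)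
Product: 8 methyl 4-[(triisopropylsilyl)oxy]-3-(2,4,6-trimethoxyphenyl)benzoate, via bridged bicyclic lactone 7 (not isolated)
Conditions: 6 (1.5 equiv), toluene, 120 °C, sealed tube, Ar
Reagents that add atoms: none
Why: The electron-poor diene C3=C4–C5=C6 of 6 and the electron-rich triple bond of 5 combine in a concerted but strongly asynchronous inverse-electron-demand Diels–Alder reaction to the 2-oxabicyclo[2.2.2]octadienone 7, which at this temperature loses its O1–C2 bridge as CO2 by retro-[4+2] and so gives the arene at the right oxidation level without an oxidant. The closest known reaction type is the thermal benzannulation of methyl coumalate and other 2-pyranones with ynamines, alkoxyalkynes, ketene acetals and siloxyalkynes. Ring B is the only ring closed, by intermolecular [4+2] closure in which pyranone C6 bonds to the aryl-bearing alkyne carbon (the future C2'–C3' bond) and pyranone C3 to the siloxy-bearing carbon (the future C4'–C5' bond), so the aryl–alkyne bond of 5 becomes the C3'–C8'' biaryl bond. No stereocentre is created in 8, since the two bridgehead centres of racemic 7 disappear on aromatisation and the symmetric trimethoxyphenyl ring makes the new axis non-stereogenic. The step needs a single orientation, oxygen para and aryl meta to the ester, and polarity matching secures it, because the carbon beta to the ynol oxygen is the nucleophilic terminus (aryl ynol ethers react with electrophiles there through the oxygen-stabilised ketenium ion, even though the aryl donor pushes the other way) and C6 of 6, the beta-carbon of the acrylate unit and the 1,6-acceptor site of the lactone, is the most electrophilic diene terminus. The linear alkyne lets the diene approach over the face of the aryl ring, away from the two ortho-methoxy groups, and the bulky TIPS group suppresses silyl migration to carbon and hydrolysis during prolonged heating.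

Step 4
Reactants: 8 methyl 4-[(triisopropylsilyl)oxy]-3-(2,4,6-trimethoxyphenyl)benzoate
Product: 9 methyl 3-(3-acetyl-2,4,6-trimethoxyphenyl)-4-[(triisopropylsilyl)oxy]benzoate
Conditions: Ac2O, Sc(OTf)3 (10 mol %), MeNO2, 50 °C
Reagents that add atoms: acetic anhydride, CC(=O)OC(C)=O
Why: Triflate-catalysed Friedel–Crafts acetylation should attack the far more electron-rich trimethoxyphenyl ring at one of its two equivalent free positions, and the first acetyl group deactivates that ring against a second acylation.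

Step 5
Reactants: 9 methyl 3-(3-acetyl-2,4,6-trimethoxyphenyl)-4-[(triisopropylsilyl)oxy]benzoate
Product: 10 methyl 3-(3-acetyl-2,4,6-trihydroxyphenyl)-4-[(triisopropylsilyl)oxy]benzoate
Conditions: BBr3 (6 equiv), CH2Cl2, −78 → 0 °C; then ice–water
Reagents that add atoms: none
Why: Lewis-acid ether cleavage with BBr3 (complexation at oxygen, bromide attack at methyl) removes the three aryl methyl ethers, while the methyl benzoate and the bulky silyl ether on the ester-deactivated oxygen are poor donors and should persist at or below 0 °C, and any desilylated material converges with 10 in step 6.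

Step 6
Reactants: 10 methyl 3-(3-acetyl-2,4,6-trihydroxyphenyl)-4-[(triisopropylsilyl)oxy]benzoate
Product: 11 methyl 3-[3-acetyl-4,6-bis(benzyloxy)-2-hydroxyphenyl]-4-(benzyloxy)benzoate
Conditions: BnBr (3.05 equiv), CsF (1.1 equiv), K2CO3 (2.2 equiv), DMF, 0 °C → rt
Reagents that add atoms: benzyl bromide, BrCc1ccccc1
Why: Fluoride frees the ring B phenoxide in the flask (desilylative Williamson etherification) and the three equivalents of BnBr should go to the three accessible oxygens, whereas the hydroxyl flanked by the aryl and acetyl groups stays free because it is the most shielded and is held in the hydrogen bond to the ketone, as in the partial alkylation of 3-substituted phloroacetophenones.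

Step 7
Reactants: 11 methyl 3-[3-acetyl-4,6-bis(benzyloxy)-2-hydroxyphenyl]-4-(benzyloxy)benzoate; 12 4-(benzyloxy)benzoyl chloride
Product: 14 methyl 4-(benzyloxy)-3-{5,7-bis(benzyloxy)-2-[4-(benzyloxy)phenyl]-4-oxo-4H-chromen-8-yl}benzoate, via 1,3-diketone 13 (not isolated)
Conditions: LiN(SiMe3)2 (3.2 equiv), THF, −78 → −20 °C; 12, −78 °C → rt; aq HCl; then p-TsOH·H2O (cat.), toluene, 90 °C
Reagents that add atoms: none
Why: C-aroylation of the lithium phenoxide–enolate dianion is the one-flask form of the Baker–Venkataraman sequence and avoids esterifying the hindered phenol, and acid-catalysed cyclodehydration of the crude diketone can use only the single free hydroxyl next to the biaryl bond, which fixes the C8'' linkage.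

Step 8
Reactants: 14 methyl 4-(benzyloxy)-3-{5,7-bis(benzyloxy)-2-[4-(benzyloxy)phenyl]-4-oxo-4H-chromen-8-yl}benzoate
Product: 15 4-(benzyloxy)-3-{5,7-bis(benzyloxy)-2-[4-(benzyloxy)phenyl]-4-oxo-4H-chromen-8-yl}benzoic acid
Conditions: LiOH, THF–MeOH–H2O, 40 °C; then 1 M HCl
Reagents that add atoms: lithium hydroxide, [Li+].[OH-]
Why: Saponification of a methyl benzoate with LiOH proceeds at mild temperature, well below the hot concentrated alkali needed to open a flavone ring, and benzyl ethers are inert to it.

Step 9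
Reactants: 15 4-(benzyloxy)-3-{5,7-bis(benzyloxy)-2-[4-(benzyloxy)phenyl]-4-oxo-4H-chromen-8-yl}benzoic acid; 16 1-(2,6-dihydroxy-4-methoxyphenyl)ethan-1-one (2',6'-dihydroxy-4'-methoxyacetophenone)
Product: 19 5,7-bis(benzyloxy)-8-[2-(benzyloxy)-5-(5-hydroxy-7-methoxy-4-oxo-4H-chromen-2-yl)phenyl]-2-[4-(benzyloxy)phenyl]-4H-chromen-4-one (4',5'',7'',4'''-tetra-O-benzylsequoiaflavone), via acid chloride 17 (not isolated), via 1,3-diketone 18 (not isolated)
Conditions: 15, (COCl)2, DMF (cat.), CH2Cl2, 0 °C → rt, evaporate; 16, LiN(SiMe3)2 (4.2 equiv), THF, −78 → −10 °C, then 17 in THF, −78 °C → rt; aq HCl; then p-TsOH·H2O (cat.), toluene, 90 °C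
Reagents that add atoms: oxalyl chloride, O=C(Cl)C(=O)Cl (chlorine of 17 only)
Why: The lithium polyanion of a 2,6-dihydroxyacetophenone is acylated at carbon by one equivalent of an aroyl chloride without phenol protection (one-flask Baker–Venkataraman variant), and because 16 is symmetric the acid-catalysed cyclodehydration gives the same 5-hydroxy-7-methoxyflavone whichever hydroxyl closes.

Step 10
Reactants: 19 4',5'',7'',4'''-tetra-O-benzylsequoiaflavone
Product: 20 sequoiaflavone
Conditions: H2 (1 atm), 10% Pd/C, THF–MeOH, rt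
Reagents that add atoms: none
Why: Catalytic hydrogenolysis cleaves the four benzyl–oxygen bonds at atmospheric pressure, conditions under which the aryl methyl ether and the C2=C3 bonds of flavones are normally inert.

**Compound list**

1 | 2,4,6-trimethoxybenzaldehyde | COc1cc(OC)c(C=O)c(OC)c1 | starting material
2 | 2-ethynyl-1,3,5-trimethoxybenzene | C#Cc1c(OC)cc(OC)cc1OC | intermediate
3 | lithium (2,4,6-trimethoxyphenyl)acetylide | [Li]C#Cc1c(OC)cc(OC)cc1OC | intermediate
4 | lithium 2-(2,4,6-trimethoxyphenyl)ethynolate | [Li]OC#Cc1c(OC)cc(OC)cc1OC | intermediate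
5 | triisopropyl{[(2,4,6-trimethoxyphenyl)ethynyl]oxy}silane | COc1cc(OC)c(C#CO[Si](C(C)C)(C(C)C)C(C)C)c(OC)c1 | intermediate
6 | methyl coumalate (methyl 2-oxo-2H-pyran-5-carboxylate) | COC(=O)C1=COC(=O)C=C1 | starting material
7 | methyl 3-oxo-8-[(triisopropylsilyl)oxy]-7-(2,4,6-trimethoxyphenyl)-2-oxabicyclo[2.2.2]octa-5,7-diene-6-carboxylate (racemic) | COC(=O)C1=CC2C(=O)OC1C(c1c(OC)cc(OC)cc1OC)=C2O[Si](C(C)C)(C(C)C)C(C)C | intermediate
8 | methyl 4-[(triisopropylsilyl)oxy]-3-(2,4,6-trimethoxyphenyl)benzoate | COC(=O)c1ccc(O[Si](C(C)C)(C(C)C)C(C)C)c(-c2c(OC)cc(OC)cc2OC)c1 | intermediate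
9 | methyl 3-(3-acetyl-2,4,6-trimethoxyphenyl)-4-[(triisopropylsilyl)oxy]benzoate | COC(=O)c1ccc(O[Si](C(C)C)(C(C)C)C(C)C)c(-c2c(OC)cc(OC)c(C(C)=O)c2OC)c1 | intermediate
10 | methyl 3-(3-acetyl-2,4,6-trihydroxyphenyl)-4-[(triisopropylsilyl)oxy]benzoate | COC(=O)c1ccc(O[Si](C(C)C)(C(C)C)C(C)C)c(-c2c(O)cc(O)c(C(C)=O)c2O)c1 | intermediate
11 | methyl 3-[3-acetyl-4,6-bis(benzyloxy)-2-hydroxyphenyl]-4-(benzyloxy)benzoate | COC(=O)c1ccc(OCc2ccccc2)c(-c2c(OCc3ccccc3)cc(OCc3ccccc3)c(C(C)=O)c2O)c1 | intermediate
12 | 4-(benzyloxy)benzoyl chloride | O=C(Cl)c1ccc(OCc2ccccc2)cc1 | starting material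
13 | methyl 4-(benzyloxy)-3-(4,6-bis(benzyloxy)-3-{3-[4-(benzyloxy)phenyl]-3-oxopropanoyl}-2-hydroxyphenyl)benzoate | COC(=O)c1ccc(OCc2ccccc2)c(-c2c(OCc3ccccc3)cc(OCc3ccccc3)c(C(=O)CC(=O)c3ccc(OCc4ccccc4)cc3)c2O)c1 | intermediate
14 | methyl 4-(benzyloxy)-3-{5,7-bis(benzyloxy)-2-[4-(benzyloxy)phenyl]-4-oxo-4H-chromen-8-yl}benzoate | COC(=O)c1ccc(OCc2ccccc2)c(-c2c(OCc3ccccc3)cc(OCc3ccccc3)c3c(=O)cc(-c4ccc(OCc5ccccc5)cc4)oc23)c1 | intermediate
15 | 4-(benzyloxy)-3-{5,7-bis(benzyloxy)-2-[4-(benzyloxy)phenyl]-4-oxo-4H-chromen-8-yl}benzoic acid | OC(=O)c1ccc(OCc2ccccc2)c(-c2c(OCc3ccccc3)cc(OCc3ccccc3)c3c(=O)cc(-c4ccc(OCc5ccccc5)cc4)oc23)c1 | intermediate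
16 | 1-(2,6-dihydroxy-4-methoxyphenyl)ethan-1-one | COc1cc(O)c(C(C)=O)c(O)c1 | starting material
17 | 4-(benzyloxy)-3-{5,7-bis(benzyloxy)-2-[4-(benzyloxy)phenyl]-4-oxo-4H-chromen-8-yl}benzoyl chloride | ClC(=O)c1ccc(OCc2ccccc2)c(-c2c(OCc3ccccc3)cc(OCc3ccccc3)c3c(=O)cc(-c4ccc(OCc5ccccc5)cc4)oc23)c1 | intermediate
18 | 1-(4-(benzyloxy)-3-{5,7-bis(benzyloxy)-2-[4-(benzyloxy)phenyl]-4-oxo-4H-chromen-8-yl}phenyl)-3-(2,6-dihydroxy-4-methoxyphenyl)propane-1,3-dione | COc1cc(O)c(C(=O)CC(=O)c2ccc(OCc3ccccc3)c(-c3c(OCc4ccccc4)cc(OCc4ccccc4)c4c(=O)cc(-c5ccc(OCc6ccccc6)cc5)oc34)c2)c(O)c1 | intermediate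
19 | 4',5'',7'',4'''-tetra-O-benzylsequoiaflavone | COc1cc(O)c2c(=O)cc(-c3ccc(OCc4ccccc4)c(-c4c(OCc5ccccc5)cc(OCc5ccccc5)c5c(=O)cc(-c6ccc(OCc7ccccc7)cc6)oc45)c3)oc2c1 | intermediate
20 | sequoiaflavone | COc1cc(O)c2c(=O)cc(-c3ccc(O)c(-c4c(O)cc(O)c5c(=O)cc(-c6ccc(O)cc6)oc45)c3)oc2c1 | target

**Step count and risks**

Total step count: 10.
Longest linear sequence: 10 steps (1 → 2 → 5 → 8 → 9 → 10 → 11 → 14 → 15 → 19 → 20). Compounds 6, 12 and 16 are purchased.

Steps most likely to fail:

**Step 3.**
- What may go wrong: both alkyne carbons are crowded, one by the two ortho-methoxy groups and the other by the TIPS group. The cycloaddition may therefore be slower than thermal decay of the ynol ether by silyl migration to carbon, hydrolysis or oligomerisation. The orientation may also erode, because the trimethoxyphenyl donor polarises the triple bond against the oxygen.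
- Fallback: the C3'–C8'' bond is made by Suzuki–Miyaura coupling instead of building ring B around it. The fallback sets out from 12 and comes back at 14.
- Commercial 1-[2,4-bis(benzyloxy)-6-hydroxyphenyl]ethan-1-one is iodinated ortho to its free hydroxyl (N-iodosuccinimide, cat. TFA, MeCN). This gives 1-[4,6-bis(benzyloxy)-2-hydroxy-3-iodophenyl]ethan-1-one F1.
- The lithium dianion of F1 is aroylated with 12 as in step 7, giving 1-[4,6-bis(benzyloxy)-2-hydroxy-3-iodophenyl]-3-[4-(benzyloxy)phenyl]propane-1,3-dione F2.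
- p-TsOH closes F2 to 5,7-bis(benzyloxy)-2-[4-(benzyloxy)phenyl]-8-iodo-4H-chromen-4-one F3.
- Miyaura borylation of methyl 4-(benzyloxy)-3-bromobenzoate [B2pin2, Pd(dppf)Cl2, KOAc, dioxane] gives methyl 4-(benzyloxy)-3-(4,4,5,5-tetramethyl-1,3,2-dioxaborolan-2-yl)benzoate F4.
- F4 is coupled with F3 [Pd(PPh3)4, K2CO3, DMF–H2O, 90 °C] to give 14.

**Step 6.**
- What may go wrong: site selectivity between the two hydroxyls ortho to the ketone may be poor, benzylation may run past three groups, and the phloroglucinol nucleus may be benzylated at carbon.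
- Fallback: selective protection is replaced by exhaustive protection followed by chelation-controlled deprotection. The fallback sets out from 10 and comes back at 11.
- Excess BnBr with Cs2CO3 and CsF (DMF, 60 °C) gives methyl 3-[3-acetyl-2,4,6-tris(benzyloxy)phenyl]-4-(benzyloxy)benzoate F5.
- MgBr2·OEt2 (toluene–Et2O, reflux) then removes one benzyl ether ortho to the carbonyl group through a magnesium chelate.
- The ether flanked on both sides, next to the biaryl bond, is twisted out of conjugation. It is therefore the more Lewis-basic and the more strained of the two, and it should be the one cleaved, giving 11.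

**Step 2.**
- What may go wrong: oxygen transfer to the crowded, electron-rich acetylide may stall, silylation may go partly to carbon, or the ynol ether may hydrolyse during isolation.
- Fallback: the same ynolate is reached by a carbenoid 1,2-aryl shift (the rearrangement stage of the Kowalski homologation) instead of by oxidation of an acetylide. The fallback sets out from 1 and comes back at 4, which is silylated to 5 as in step 2.
- LiCHBr2 [CH2Br2, LiN(i-Pr)2, THF, −90 °C] adds to 1 to give racemic 2,2-dibromo-1-(2,4,6-trimethoxyphenyl)ethan-1-ol F6.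
- Dess–Martin periodinane (NaHCO3 buffer, CH2Cl2) oxidises F6 to 2,2-dibromo-1-(2,4,6-trimethoxyphenyl)ethan-1-one F7.
- LiN(SiMe3)2 and then n-BuLi (THF, −78 °C → rt) convert F7 into 4 by enolisation, bromine–lithium exchange and migration of the electron-rich aryl group.

**Further compounds**

F1 | step 3 | 1-[4,6-bis(benzyloxy)-2-hydroxy-3-iodophenyl]ethan-1-one | CC(=O)c1c(O)c(I)c(OCc2ccccc2)cc1OCc1ccccc1
F2 | step 3 | 1-[4,6-bis(benzyloxy)-2-hydroxy-3-iodophenyl]-3-[4-(benzyloxy)phenyl]propane-1,3-dione | O=C(CC(=O)c1ccc(OCc2ccccc2)cc1)c1c(O)c(I)c(OCc2ccccc2)cc1OCc1ccccc1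
F3 | step 3 | 5,7-bis(benzyloxy)-2-[4-(benzyloxy)phenyl]-8-iodo-4H-chromen-4-one | O=c1cc(-c2ccc(OCc3ccccc3)cc2)oc2c(I)c(OCc3ccccc3)cc(OCc3ccccc3)c12
F4 | step 3 | methyl 4-(benzyloxy)-3-(4,4,5,5-tetramethyl-1,3,2-dioxaborolan-2-yl)benzoate | COC(=O)c1ccc(OCc2ccccc2)c(B2OC(C)(C)C(C)(C)O2)c1
F5 | step 6 | methyl 3-[3-acetyl-2,4,6-tris(benzyloxy)phenyl]-4-(benzyloxy)benzoate | COC(=O)c1ccc(OCc2ccccc2)c(-c2c(OCc3ccccc3)cc(OCc3ccccc3)c(C(C)=O)c2OCc2ccccc2)c1
F6 | step 2 | 2,2-dibromo-1-(2,4,6-trimethoxyphenyl)ethan-1-ol (racemic) | COc1cc(OC)c(C(O)C(Br)Br)c(OC)c1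
F7 | step 2 | 2,2-dibromo-1-(2,4,6-trimethoxyphenyl)ethan-1-one | COc1cc(OC)c(C(=O)C(Br)Br)c(OC)c1
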